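**Strategy**

Everything rests on cutting the ten-membered carbocycle at C1–C10. In that ring the C1 ketone and the C8 oxygen stand 1,4 to each other through C10 and C9, which is the pattern left when an acyl radical adds to the β-carbon of an enone. One operation, 10-endo cyclisation of a C1 acyl radical onto the C9=C10 alkene of a crotonyl ketone, closes the carbocycle, forms C1–C10 and sets C10. The precursor is an open-chain phenyl selenoester that already carries the trans-4,5-epoxide, the 6S butenolide ring with its C13 acetate, and the (E)-crotonyl ketone on C7; its three stereocentres come from a Sharpless epoxidation and a catalyst-controlled ynone reduction.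

Key step: step 12

**Remarks on the chemistry**

- Germacrane numbering is used throughout: ring carbons C1–C10, lactone carbons C11–C13, C14 on C10, C15 on C4.
- The selenoester 17 and the diketone 18 agree with the target at C4, C5, C6 and C10 and with an epoxide derived from (E)-geraniol; no structural correction was needed and both are used as drawn.
- Assumption: D-(−)-diethyl tartrate gives the (2R,3R)-epoxide of geraniol, the mirror image of the (2S,3S)-epoxide formed with the L-(+)-ester.
- C6–O and C5–O are syn in the target, whereas Felkin-type addition to the epoxy aldehyde favours anti. C6 is therefore set by reagent control (steps 3–5).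
- The C13 acetate is carried through the cyclisation, and the selenoester is made only in the last step before it.

**Route**

Step 1
Reactants: 1 geraniol
Product: 2 [(2R,3R)-3-methyl-3-(4-methylpent-3-en-1-yl)oxiran-2-yl]methanol
Conditions: Ti(OiPr)4 (5 mol%), D-(−)-diethyl tartrate (7 mol%), t-BuOOH, 4 Å MS, CH2Cl2, −20 °C
Reagents that add atoms: tert-butyl hydroperoxide CC(C)(C)OO
Why: Sharpless asymmetric epoxidation, in which the allylic hydroxyl binds the titanium tartrate so that only the 2,3-alkene reacts and the D-(−)-ligand should deliver oxygen to the face that gives the 2R,3R epoxide, the future C5 and C4 (both R).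

Step 2
Reactants: 2 [(2R,3R)-3-methyl-3-(4-methylpent-3-en-1-yl)oxiran-2-yl]methanol
Product: 3 (2S,3R)-3-methyl-3-(4-methylpent-3-en-1-yl)oxirane-2-carbaldehyde
Conditions: TEMPO (10 mol%), PhI(OAc)2, CH2Cl2, 23 °C
Reagents that add atoms: none
Why: Nitroxyl-catalysed oxidation of a primary alcohol stops at the aldehyde under near-neutral conditions that spare the trisubstituted epoxide and the remote alkene (the descriptor at the oxirane CH changes only because the formyl group outranks the ring carbon).

Step 3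
Reactants: 3 (2S,3R)-3-methyl-3-(4-methylpent-3-en-1-yl)oxirane-2-carbaldehyde; 4 methyl propiolate
Product: 6 methyl 4-hydroxy-4-[(2R,3R)-3-methyl-3-(4-methylpent-3-en-1-yl)oxiran-2-yl]but-2-ynoate as a mixture of C6 epimers, via lithium methyl propiolate 5 (not isolated)
Conditions: LiN(SiMe3)2, THF, −78 °C; then 3; AcOH, −78 °C
Reagents that add atoms: none
Why: 1,2-Addition of a lithium acetylide to an aldehyde forms C6–C7 at −78 °C, and the epimers are not separated because C6 is reset in steps 4 and 5.

Step 4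
Reactants: 6 methyl 4-hydroxy-4-[(2R,3R)-3-methyl-3-(4-methylpent-3-en-1-yl)oxiran-2-yl]but-2-ynoate (C6 epimers)
Product: 7 methyl 4-[(2S,3R)-3-methyl-3-(4-methylpent-3-en-1-yl)oxiran-2-yl]-4-oxobut-2-ynoate
Conditions: Dess–Martin periodinane, pyridine, CH2Cl2, 0 °C
Reagents that add atoms: none
Why: Dess–Martin oxidation of a propargylic alcohol converges both C6 epimers on one ynone under buffered conditions that should not open the epoxide.

Step 5
Reactants: 7 methyl 4-[(2S,3R)-3-methyl-3-(4-methylpent-3-en-1-yl)oxiran-2-yl]-4-oxobut-2-ynoate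
Product: 8 methyl (4S)-4-hydroxy-4-[(2R,3R)-3-methyl-3-(4-methylpent-3-en-1-yl)oxiran-2-yl]but-2-ynoate
Conditions: Ru[(R,R)-TsNCH(Ph)CH(Ph)NH](p-cymene) (2 mol%), i-PrOH, 23 °C
Reagents that add atoms: none
Why: Noyori asymmetric transfer hydrogenation of an alkynyl ketone, in which the alkyne is the recognised π-group, so the (R,R)-catalyst should override the substrate bias and give the 6S carbinol, syn to the epoxide oxygen.

Step 6
Reactants: 8 methyl (4S)-4-hydroxy-4-[(2R,3R)-3-methyl-3-(4-methylpent-3-en-1-yl)oxiran-2-yl]but-2-ynoate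
Product: 11 (5R)-3-(hydroxymethyl)-5-[(2R,3R)-3-methyl-3-(4-methylpent-3-en-1-yl)oxiran-2-yl]-4-(trimethylstannyl)furan-2(5H)-one, via lithium alkoxide 9 (not isolated), via butenolide vinylcuprate 10 (not isolated)
Conditions: LiN(SiMe3)2 (1.0 equiv), THF, −78 °C; Li[Me3SnCu(SPh)] (1.3 equiv), −78 to −40 °C; CH2O (monomer in THF), −78 °C; AcOH
Reagents that add atoms: lithium (phenylthio)(trimethylstannyl)cuprate [Li+].C[Sn](C)(C)[Cu-]Sc1ccccc1; formaldehyde C=O
Why: Syn stannylcupration of a γ-hydroxy ynoate puts tin on C7 and copper on C11 with the C6 alkoxide cis to the ester, so lactonisation locks the alkene geometry and the C11 vinylcopper is then captured by formaldehyde (tandem conjugate addition, lactonisation and electrophile capture), C6 being untouched (its descriptor reads R only because tin outranks oxygen).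

Step 7
Reactants: 11 (5R)-3-(hydroxymethyl)-5-[(2R,3R)-3-methyl-3-(4-methylpent-3-en-1-yl)oxiran-2-yl]-4-(trimethylstannyl)furan-2(5H)-one
Product: 12 [(5R)-5-[(2R,3R)-3-methyl-3-(4-methylpent-3-en-1-yl)oxiran-2-yl]-2-oxo-4-(trimethylstannyl)-2,5-dihydrofuran-3-yl]methyl acetate
Conditions: Ac2O, pyridine, DMAP (cat.), CH2Cl2, 0 °C
Reagents that add atoms: acetic anhydride CC(=O)OC(C)=O
Why: Acetylation of the primary allylic alcohol installs the C13 acetate of the target under conditions too weakly basic to remove the C6 proton.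

Step 8
Reactants: 12 [(5R)-5-[(2R,3R)-3-methyl-3-(4-methylpent-3-en-1-yl)oxiran-2-yl]-2-oxo-4-(trimethylstannyl)-2,5-dihydrofuran-3-yl]methyl acetate; 13 (E)-but-2-enoyl chloride
Product: 14 [(5S)-4-[(E)-but-2-enoyl]-5-[(2R,3R)-3-methyl-3-(4-methylpent-3-en-1-yl)oxiran-2-yl]-2-oxo-2,5-dihydrofuran-3-yl]methyl acetate
Conditions: Pd2(dba)3 (3 mol%), AsPh3 (12 mol%), THF, 50 °C
Reagents that add atoms: none
Why: Stille acylation, in which the acid chloride adds rapidly to zerovalent palladium, the trimethylstannyl group transfers C7, and the weakly donating arsine ligand disfavours ionisation of the C13 allylic acetate.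

Step 9
Reactants: 14 [(5S)-4-[(E)-but-2-enoyl]-5-[(2R,3R)-3-methyl-3-(4-methylpent-3-en-1-yl)oxiran-2-yl]-2-oxo-2,5-dihydrofuran-3-yl]methyl acetate
Product: 15 [(5S)-4-[(E)-but-2-enoyl]-5-[(2R,3R)-3-methyl-3-(3-oxopropyl)oxiran-2-yl]-2-oxo-2,5-dihydrofuran-3-yl]methyl acetate
Conditions: O3, pyridine, CH2Cl2, −78 °C (Sudan Red 7B end point)
Reagents that add atoms: ozone [O-][O+]=O
Why: Pyridine-mediated ozonolysis cleaves the electron-rich trisubstituted alkene much faster than the enone or butenolide alkenes and gives the C1 aldehyde directly, so no reductant meets the dienone.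

Step 10
Reactants: 15 [(5S)-4-[(E)-but-2-enoyl]-5-[(2R,3R)-3-methyl-3-(3-oxopropyl)oxiran-2-yl]-2-oxo-2,5-dihydrofuran-3-yl]methyl acetate
Product: 16 3-[(2R,3R)-3-[(2S)-4-(acetoxymethyl)-3-[(E)-but-2-enoyl]-5-oxo-2,5-dihydrofuran-2-yl]-2-methyloxiran-2-yl]propanoic acid
Conditions: NaClO2, NaH2PO4, 2-methyl-2-butene, t-BuOH/H2O, 0 °C
Reagents that add atoms: sodium chlorite [Na+].[O-]Cl=O
Why: Pinnick oxidation converts the aldehyde to the acid in a phosphate buffer with a hypochlorite scavenger, conditions that tolerate epoxides, enones and esters.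

Step 11
Reactants: 16 3-[(2R,3R)-3-[(2S)-4-(acetoxymethyl)-3-[(E)-but-2-enoyl]-5-oxo-2,5-dihydrofuran-2-yl]-2-methyloxiran-2-yl]propanoic acid
Product: 17 Se-phenyl 3-[(2R,3R)-3-[(2S)-4-(acetoxymethyl)-3-[(E)-but-2-enoyl]-5-oxo-2,5-dihydrofuran-2-yl]-2-methyloxiran-2-yl]propaneselenoate
Conditions: N-(phenylseleno)phthalimide, Bu3P (premixed), CH2Cl2, −30 °C
Reagents that add atoms: N-(phenylseleno)phthalimide O=C1N([Se]c2ccccc2)C(=O)c2ccccc12
Why: Grieco-type selenoesterification, in which the phosphine is consumed by the selenium electrophile before the acid is added and the acyloxyphosphonium ion is captured by selenolate as it forms, which keeps both nucleophiles away from the dienone.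

Step 12
Reactants: 17 Se-phenyl 3-[(2R,3R)-3-[(2S)-4-(acetoxymethyl)-3-[(E)-but-2-enoyl]-5-oxo-2,5-dihydrofuran-2-yl]-2-methyloxiran-2-yl]propaneselenoate
Product: 18 (4R,5R,6S,10R)-13-acetoxy-4,5-epoxy-1,8-dioxogermacr-7(11)-en-12,6-olide
Conditions: (Me3Si)3SiH (1.5 equiv), AIBN (0.3 equiv), PhH, 80 °C, syringe-pump addition, 3 mM
Reagents that add atoms: none
Why: The tris(trimethylsilyl)silyl radical abstracts the phenylseleno group, the nucleophilic primary acyl radical (slow to lose CO) adds to the electron-poor β-carbon C10 of the crotonyl ketone, and the C9 α-keto radical takes hydrogen from the silane to carry the chain. The closest known reaction type is the acyl radical macrocyclisation of ω-enone phenyl selenoesters to macrocyclic 1,4-diketones. The one new ring is closed in the 10-endo-trig mode, both alkene carbons ending inside it. C10 is the only new stereocentre and is under substrate control: the trans-epoxide and the planar butenolide restrict the folding of the chain, which should favour the alkene face that leaves the methyl group pseudo-equatorial (10R), and since C10 is α to the new ketone it can be equilibrated if selectivity is poor. The step needs attack at C10 and not at C7 or C11, and cyclisation ahead of reduction of the acyl radical; C7=C11 is tetrasubstituted and a seven- or eight-membered ring through it would have to contain the trans-fused epoxide, while slow addition at high dilution keeps the silane concentration low. No radical arises next to the epoxide and the neutral medium leaves the acidic C6–H alone.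

Step 13
Reactants: 18 (4R,5R,6S,10R)-13-acetoxy-4,5-epoxy-1,8-dioxogermacr-7(11)-en-12,6-olide
Product: 19 (4R,5R,6S,8S,10R)-13-acetoxy-4,5-epoxy-8-hydroxy-1-oxogermacr-7(11)-en-12,6-olide
Conditions: (R)-2-methyl-CBS-oxazaborolidine (20 mol%), catecholborane (1.1 equiv), PhMe, −78 °C
Reagents that add atoms: none
Why: Corey–Bakshi–Shibata reduction, in which the catalyst–borane complex should reduce the conjugated, electrophilic C8 ketone 1,2 from the face set by the (R)-oxazaborolidine (alkenyl as the large group, giving 8S) faster than the hindered, poorly differentiated dialkyl ketone at C1.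

Step 14
Reactants: 19 (4R,5R,6S,8S,10R)-13-acetoxy-4,5-epoxy-8-hydroxy-1-oxogermacr-7(11)-en-12,6-olide; 20 angelic acid
Product: 22 CNP0229937.2 (4R,5R,6S,8S,10R)-13-acetoxy-8-angeloyloxy-4,5-epoxy-1-oxogermacr-7(11)-en-12,6-olide, via angelic mixed anhydride 21 (not isolated)
Conditions: 2,4,6-Cl3C6H2COCl, Et3N, PhMe, 23 °C; then 19, 75 °C
Reagents that add atoms: none
Why: Yamaguchi esterification through the preformed mixed anhydride, run without 4-dimethylaminopyridine, acylates the secondary alcohol with retention at C8 and is the established way to make angelates without Z to E isomerisation.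

**Compound list**

1 | geraniol, (2E)-3,7-dimethylocta-2,6-dien-1-ol | CC(C)=CCC/C(C)=C/CO | starting material
2 | [(2R,3R)-3-methyl-3-(4-methylpent-3-en-1-yl)oxiran-2-yl]methanol | CC(C)=CCC[C@@]1(C)O[C@@H]1CO | intermediate
3 | (2S,3R)-3-methyl-3-(4-methylpent-3-en-1-yl)oxirane-2-carbaldehyde | CC(C)=CCC[C@@]1(C)O[C@@H]1C=O | intermediate
4 | methyl propiolate | C#CC(=O)OC | starting material
5 | lithium methyl propiolate (methyl 3-lithioprop-2-ynoate) | [Li]C#CC(=O)OC | intermediate (not isolated)
6 | methyl 4-hydroxy-4-[(2R,3R)-3-methyl-3-(4-methylpent-3-en-1-yl)oxiran-2-yl]but-2-ynoate, both C6 epimers | CC(C)=CCC[C@@]1(C)O[C@@H]1C(O)C#CC(=O)OC | intermediate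
7 | methyl 4-[(2S,3R)-3-methyl-3-(4-methylpent-3-en-1-yl)oxiran-2-yl]-4-oxobut-2-ynoate | CC(C)=CCC[C@@]1(C)O[C@@H]1C(=O)C#CC(=O)OC | intermediate
8 | methyl (4S)-4-hydroxy-4-[(2R,3R)-3-methyl-3-(4-methylpent-3-en-1-yl)oxiran-2-yl]but-2-ynoate | CC(C)=CCC[C@@]1(C)O[C@@H]1[C@@H](O)C#CC(=O)OC | intermediate
9 | lithium alkoxide of 8 | CC(C)=CCC[C@@]1(C)O[C@@H]1[C@@H]([O-])C#CC(=O)OC.[Li+] | intermediate (not isolated)
10 | lithium (phenylthio)cuprate of the 4-(trimethylstannyl)butenolide, copper on C11 | CC(C)=CCC[C@@]1(C)O[C@@H]1[C@H]1OC(=O)C([Cu-]Sc2ccccc2)=C1[Sn](C)(C)C.[Li+] | intermediate (not isolated)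
11 | (5R)-3-(hydroxymethyl)-5-[(2R,3R)-3-methyl-3-(4-methylpent-3-en-1-yl)oxiran-2-yl]-4-(trimethylstannyl)furan-2(5H)-one | CC(C)=CCC[C@@]1(C)O[C@@H]1[C@H]1OC(=O)C(CO)=C1[Sn](C)(C)C | intermediate
12 | [(5R)-5-[(2R,3R)-3-methyl-3-(4-methylpent-3-en-1-yl)oxiran-2-yl]-2-oxo-4-(trimethylstannyl)-2,5-dihydrofuran-3-yl]methyl acetate | CC(C)=CCC[C@@]1(C)O[C@@H]1[C@H]1OC(=O)C(COC(C)=O)=C1[Sn](C)(C)C | intermediate
13 | (E)-but-2-enoyl chloride | C/C=C/C(Cl)=O | starting material
14 | [(5S)-4-[(E)-but-2-enoyl]-5-[(2R,3R)-3-methyl-3-(4-methylpent-3-en-1-yl)oxiran-2-yl]-2-oxo-2,5-dihydrofuran-3-yl]methyl acetate | CC(C)=CCC[C@@]1(C)O[C@@H]1[C@H]1OC(=O)C(COC(C)=O)=C1C(=O)/C=C/C | intermediate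
15 | [(5S)-4-[(E)-but-2-enoyl]-5-[(2R,3R)-3-methyl-3-(3-oxopropyl)oxiran-2-yl]-2-oxo-2,5-dihydrofuran-3-yl]methyl acetate | O=CCC[C@@]1(C)O[C@@H]1[C@H]1OC(=O)C(COC(C)=O)=C1C(=O)/C=C/C | intermediate
16 | 3-[(2R,3R)-3-[(2S)-4-(acetoxymethyl)-3-[(E)-but-2-enoyl]-5-oxo-2,5-dihydrofuran-2-yl]-2-methyloxiran-2-yl]propanoic acid | OC(=O)CC[C@@]1(C)O[C@@H]1[C@H]1OC(=O)C(COC(C)=O)=C1C(=O)/C=C/C | intermediate
17 | Se-phenyl 3-[(2R,3R)-3-[(2S)-4-(acetoxymethyl)-3-[(E)-but-2-enoyl]-5-oxo-2,5-dihydrofuran-2-yl]-2-methyloxiran-2-yl]propaneselenoate | O=C([Se]c1ccccc1)CC[C@@]1(C)O[C@@H]1[C@H]1OC(=O)C(COC(C)=O)=C1C(=O)/C=C/C | intermediate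
18 | (4R,5R,6S,10R)-13-acetoxy-4,5-epoxy-1,8-dioxogermacr-7(11)-en-12,6-olide | O=C1C[C@@H](C)C(=O)CC[C@@]2(C)O[C@@H]2[C@H]2OC(=O)C(COC(C)=O)=C12 | intermediate
19 | (4R,5R,6S,8S,10R)-13-acetoxy-4,5-epoxy-8-hydroxy-1-oxogermacr-7(11)-en-12,6-olide | O[C@H]1C[C@@H](C)C(=O)CC[C@@]2(C)O[C@@H]2[C@H]2OC(=O)C(COC(C)=O)=C12 | intermediate
20 | angelic acid, (Z)-2-methylbut-2-enoic acid | C/C=C(/C)C(=O)O | starting material
21 | (Z)-2-methylbut-2-enoic 2,4,6-trichlorobenzoic anhydride | C/C=C(/C)C(=O)OC(=O)c1c(Cl)cc(Cl)cc1Cl | intermediate (not isolated)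
22 | CNP0229937.2, (4R,5R,6S,8S,10R)-13-acetoxy-8-angeloyloxy-4,5-epoxy-1-oxogermacr-7(11)-en-12,6-olide | C/C=C(/C)C(=O)O[C@H]1C[C@@H](C)C(=O)CC[C@@]2(C)O[C@@H]2[C@H]2OC(=O)C(COC(C)=O)=C12 | target

**Count and risks**

Total step count: 14. Longest linear sequence: 14 steps (1 to 22).

The three steps most likely to fail:

Step 12 (macrocyclisation). Hydrogen transfer to the acyl radical before ring closure, or oligomerisation, may outrun the ten-membered ring formation; poor facial selectivity at C10 is the secondary concern. Fallback: the same C1–C10 bond would be made by polar umpolung in place of a radical chain. Aldehyde 15, taken before steps 10 and 11, is treated with a triazolium-derived N-heterocyclic carbene and a weak base at high dilution (intramolecular Stetter reaction), the Breslow intermediate adding to C10. This sets out from 15 and comes back at 18; no compound outside the list is made (entry F0).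

Step 6 (stannylcupration with capture). The vinylcopper intermediate may be protonated or may revert before formaldehyde captures it, so that the C13 carbon is lost. Fallback: both ring substituents would be brought in by cross-coupling. Starting from 8, Me3SnSnMe3 with Pd(PPh3)4 (syn bis-stannylation, lactonisation on work-up) gives the 3,4-bis(trimethylstannyl)butenolide F1. Stille acylation with 13, expected to take place first at the β-tin on C7, gives the 4-crotonyl-3-stannylbutenolide F2. Iodine gives the 3-iodobutenolide F3. Stille coupling with Bu3SnCH2OH gives the 3-(hydroxymethyl)butenolide F4, and acetylation (Ac2O, pyridine) returns to the route at 14.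

Step 8 (Stille acylation). Transmetalation from the hindered, electron-poor tetrasubstituted vinylstannane may be too slow, letting protodestannylation or palladium insertion into the allylic acetate compete. Fallback: the C7–C8 bond would be made by carbonyl addition. Starting from 12, iodine gives the 4-iodobutenolide F5. A Nozaki–Hiyama–Kishi reaction with (E)-but-2-enal (CrCl2, NiCl2 cat., DMF) gives the bis-allylic alcohol F6 as a mixture at C8, and Dess–Martin oxidation returns to the route at 14.

**Further compounds**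

F0 | step 12 | none | none
F1 | step 6 | (5R)-5-[(2R,3R)-3-methyl-3-(4-methylpent-3-en-1-yl)oxiran-2-yl]-3,4-bis(trimethylstannyl)furan-2(5H)-one | CC(C)=CCC[C@@]1(C)O[C@@H]1[C@H]1OC(=O)C([Sn](C)(C)C)=C1[Sn](C)(C)C
F2 | step 6 | (5S)-4-[(E)-but-2-enoyl]-5-[(2R,3R)-3-methyl-3-(4-methylpent-3-en-1-yl)oxiran-2-yl]-3-(trimethylstannyl)furan-2(5H)-one | CC(C)=CCC[C@@]1(C)O[C@@H]1[C@H]1OC(=O)C([Sn](C)(C)C)=C1C(=O)/C=C/C
F3 | step 6 | (5S)-4-[(E)-but-2-enoyl]-3-iodo-5-[(2R,3R)-3-methyl-3-(4-methylpent-3-en-1-yl)oxiran-2-yl]furan-2(5H)-one | CC(C)=CCC[C@@]1(C)O[C@@H]1[C@H]1OC(=O)C(I)=C1C(=O)/C=C/C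
F4 | step 6 | (5S)-4-[(E)-but-2-enoyl]-3-(hydroxymethyl)-5-[(2R,3R)-3-methyl-3-(4-methylpent-3-en-1-yl)oxiran-2-yl]furan-2(5H)-one | CC(C)=CCC[C@@]1(C)O[C@@H]1[C@H]1OC(=O)C(CO)=C1C(=O)/C=C/C
F5 | step 8 | [(5R)-4-iodo-5-[(2R,3R)-3-methyl-3-(4-methylpent-3-en-1-yl)oxiran-2-yl]-2-oxo-2,5-dihydrofuran-3-yl]methyl acetate | CC(C)=CCC[C@@]1(C)O[C@@H]1[C@H]1OC(=O)C(COC(C)=O)=C1I
F6 | step 8 | [(5S)-4-[(E)-1-hydroxybut-2-en-1-yl]-5-[(2R,3R)-3-methyl-3-(4-methylpent-3-en-1-yl)oxiran-2-yl]-2-oxo-2,5-dihydrofuran-3-yl]methyl acetate, both C8 epimers | CC(C)=CCC[C@@]1(C)O[C@@H]1[C@H]1OC(=O)C(COC(C)=O)=C1C(O)/C=C/C
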